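| setting | oak | maple | flask |
|---|---|---|---|
| substrate | 0.52 M | 0.26 M | 0.52 M |
| remark | the very flask that is asked about, followed so far | run made earlier |  |
| time |  |  | 15 d |

| run | time / d | substrate / % | target / % | isomer of the product B / % |
|---|---|---|---|---|
| oak | 2.08 | 33.3 | 21.0 | 22.8 |
| oak | 4.00 | 33.5 | 20.6 | 24.7 |
| oak | 6.00 | 32.6 | 20.8 | 24.9 |
| oak | 8.00 | 32.6 | 20.3 | 24.8 |
| maple | 1.25 | 35.5 | 22.1 | 19.8 |
| maple | 4.00 | 33.2 | 21.0 | 24.6 |
| maple | 6.00 | 32.7 | 20.1 | 24.7 |
| maple | 10.0 | 32.0 | 20.8 | 24.8 |

(standard deviation of a reading: 0.3 percentage points)

- the reaction counts as stopped when no species that holds the substrate changes by six tenths of a point or more over the second half of the time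

- why nothing more happens at 15 d, or that something still does (it is still moving / all of the substrate has reacted / forward and back rates have come level)
- part of the substrate gone at 15 d
- the target standing at 15 d, as a percentage of the substrate charged
- the isomer of the product B standing at 15 d, as a percentage of the substrate charged

1. The asked flask, with [substrate] = 0.52 M, is the oak run carried on. The maple run, with [substrate] = 0.26 M, reads the same percentages as oak at 4.00 d within the scatter, so you may pool the two.

2. Now turn the question round. For this flask still to be moving, a species must change by 0.6 percentage points or more between 7.50 d and 15 d.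

3. Isomer of the product B shows the pace. Its six readings from 4.00 d onward average 24.8%. It stands 5 points short of that at 1.25 d in maple and 2 points short at 2.08 d in oak. These two scattered readings give 0.618 d as the approach half-life (a relaxation half-life), the time in which the distance to the plateau halves.

4. If the gap goes on halving at this pace, my reckoned gap in this flask at 7.50 d is 0.0044 points, far less than the 0.6 points needed. Still moving then needs a second, slower process.

5. The hint of that is the substrate: maple's is down 1.2 points from 4.00 d to 10.0 d and oak's 0.9 points from 4.00 d to 8.00 d, against a scatter of 0.42 points on a difference. But at 6.00 d both runs already read about 32.6%, and after that the fall rests on maple's last reading. I read this, not with certainty, as scatter. With substrate averaging 32.8%, my reckoning is that forward and back rates have come level at 67.2% conversion, with target at 20.6% and isomer of the product B at 24.8%.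

6. The forecast says it is still moving, with 68.8% gone, target 20.4% and isomer of the product B 24.8%, and of the substrate's slope it says “That is more than noise”.

7. The simulated flask gives: forward and back rates have come level, 67.2% gone, target 20.7%, isomer of the product B 24.9%.

    substrate ⇌ target (K = 0.630, k = 0.466 h⁻¹)
    target ⇌ isomer of the product A (K = 0.228, k = 0.0104 h⁻¹)
    isomer of the product A ⇌ isomer of the product B (K = 5.28, k = 0.0928 h⁻¹)
    isomer of the product B ⇌ substrate (k = 0.0328 h⁻¹)
    target ⇌ isomer of the product C (K = 0.820, k = 0.0721 h⁻¹)

8. Take the same flask read at 6.0 d. With the approach half-life of 0.618 d, the reckoned gap of isomer of the product B at that reading is 0.024 points, far below the scatter of 0.3 points. That neighbour gives 67.2% gone, target 20.7% and isomer of the product B 24.9%.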